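**Retrosynthetic overview**
- The strategy rests on the only ring of the target, a 1,4-disubstituted benzene ring. C4 carries the OH, and C1, para to it, carries the CH2CH2CO2C26H53 chain.
- First cut: O–H back to O–SiMe3, and the arene back to the 1,4-cyclohexadiene one oxidation level lower (double bonds C1=C2 and C4=C5).
- Key cut: C2–C3 and C1–C6 in a [4+2] sense. C3–C4(O)–C5–C6 come from 2-(trimethylsilyloxy)buta-1,3-diene, and C1–C2 come from the terminal alkyne of hexacosyl pent-4-ynoate.
- Last cut: the ester C–O bond, back to pent-4-ynoic acid and hexacosan-1-ol.
- Ring order: there is a single ring, closed in step 2 and aromatised in step 3.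

Key step: step 2

Remark: the target has no stereocentre and no stereogenic double bond, so only regiochemistry (para against meta) must be controlled. The C26 compounds are waxy and are handled in warm or dilute solution.

**Step 1**
Reactants: 1 pent-4-ynoic acid (1.2 equiv); 2 hexacosan-1-ol
Product: 3 hexacosyl pent-4-ynoate
Conditions: DCC (1.3 equiv), DMAP (0.1 equiv), CH2Cl2/THF 1:1, 35 °C; filter, chromatography (hexane/EtOAc)
Reagents that add atoms: none
Why: This is a Steglich esterification, in which carbodiimide activation of the acid with DMAP as acyl-transfer catalyst should acylate the unhindered primary alcohol under neutral conditions that leave the terminal alkyne untouched, and no stereocentre is formed.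

**Step 2**
Reactants: 3 hexacosyl pent-4-ynoate; 4 2-(trimethylsilyloxy)buta-1,3-diene (1.5 equiv)
Product: 5 hexacosyl 3-[4-(trimethylsilyloxy)cyclohexa-1,4-dien-1-yl]propanoate
Conditions: CoBr2(dppe) (10 mol %), Zn powder (20 mol %), anhydrous ZnI2 (20 mol %), CH2Cl2, 25–30 °C, Ar; filter through a short pad of Et3N-deactivated silica (Et2O/pentane), use crude
Reagents that add atoms: none
Why: Zn reduces the divalent cobalt of CoBr2(dppe) and ZnI2 abstracts the remaining halide, giving a cationic monovalent cobalt–dppe fragment that binds the s-cis diene 4 and the terminal alkyne of 3 at the same metal. Oxidative coupling of the two π-systems should give a trivalent cobaltacycle with one new C–C bond and reductive elimination makes the second, so C2–C3 and C1–C6 are formed and the six-membered carbocycle closes in an intermolecular formal [4+2] mode (four carbons from 4, two from 3) as the skipped 1,4-diene. The closest known reaction type is the cobalt–diphosphine catalysed neutral Diels–Alder reaction of unactivated terminal alkynes with 2-substituted buta-1,3-dienes, 2-silyloxydienes included, so no electron-poor dienophile is required and the ester, two CH2 groups away from the alkyne, is a spectator. No stereocentre arises, because every ring carbon of 5 is either sp2 or a CH2 group. The selectivity needed is para over meta: the substrates differ clearly in size at the two alkyne ends (H against CH2CH2CO2R) and at the two diene halves (C–OSiMe3 against CH), and the chelating dppe ligand with its P-phenyl groups turns this difference into the arrangement in which the alkyl-bearing alkyne carbon bonds to the diene CH2 remote from the silyloxy carbon. Excess diene, the non-coordinating solvent and dry ZnI2 should hold back alkyne cyclotrimerisation and cleavage of the enol ether.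

**Step 3**
Reactants: 5 hexacosyl 3-[4-(trimethylsilyloxy)cyclohexa-1,4-dien-1-yl]propanoate
Product: 7 hexacosyl 3-(4-hydroxyphenyl)propanoate (target), via aryl trimethylsilyl ether 6 (not isolated)
Conditions: DDQ (1.05 equiv), toluene, 0 °C to rt; filter; then 1 M aq HCl, THF, rt; NaHCO3 wash, chromatography or recrystallisation
Reagents that add atoms: none
Why: This is a DDQ dehydrogenative aromatisation followed by acid hydrolysis of an aryl silyl ether, in which DDQ takes a hydride from a doubly allylic ring CH2 of 5 and proton loss gives the arene with gain of aromatic stabilisation, the phenol stays masked while oxidant is present, and the very labile ArO–SiMe3 bond is then cleaved by dilute acid under conditions that should leave the primary alkyl ester intact.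

**Compound list**
1 | pent-4-ynoic acid | C#CCCC(=O)O | starting material
2 | hexacosan-1-ol | CCCCCCCCCCCCCCCCCCCCCCCCCCO | starting material
3 | hexacosyl pent-4-ynoate | CCCCCCCCCCCCCCCCCCCCCCCCCCOC(=O)CCC#C | intermediate
4 | 2-(trimethylsilyloxy)buta-1,3-diene | C=CC(=C)O[Si](C)(C)C | starting material
5 | hexacosyl 3-[4-(trimethylsilyloxy)cyclohexa-1,4-dien-1-yl]propanoate | CCCCCCCCCCCCCCCCCCCCCCCCCCOC(=O)CCC1=CCC(O[Si](C)(C)C)=CC1 | intermediate
6 | hexacosyl 3-[4-(trimethylsilyloxy)phenyl]propanoate | CCCCCCCCCCCCCCCCCCCCCCCCCCOC(=O)CCc1ccc(O[Si](C)(C)C)cc1 | intermediate
7 | hexacosyl 3-(4-hydroxyphenyl)propanoate | CCCCCCCCCCCCCCCCCCCCCCCCCCOC(=O)CCc1ccc(O)cc1 | target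

Total step count: 3
Longest linear sequence: 3 steps (2 → 3 → 5 → 7)

**Steps most likely to fail**

1. **Step 2 (key step).**
   - Risk: leakage into the meta regioisomer, cyclotrimerisation of the terminal alkyne at cobalt, or ZnI2-promoted loss of the silyl enol ether of the diene before it is bound.
   - Fallback: the ring is bought instead of built. Setting out from 2, Fischer esterification with purchased 3-(4-hydroxyphenyl)propanoic acid (cat. TsOH, toluene, Dean–Stark reflux) should acylate only the aliphatic alcohol, because a phenol is not esterified under these equilibrium conditions. This comes back to the route at 7, and no compound outside the list is made on the way (F0).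

2. **Step 3.**
   - Risk: early loss of the silyl group by the acidic hydroquinone formed from DDQ, followed by further oxidation of the free 4-alkylphenol at the benzylic CH2 through quinone methide formation. Adduct formation between DDQ and the electron-rich enol ether is a second possibility.
   - Fallback: setting out from 5, the enol ether is hydrolysed on purpose (1 M aq HCl, THF, 0 °C) to the β,γ-unsaturated ketone hexacosyl 3-(4-oxocyclohex-1-en-1-yl)propanoate F1.
   - This ketone is then aromatised by aerobic palladium-catalysed ketone dehydrogenation (Pd(OCOCF3)2, 2-(dimethylamino)pyridine, TsOH, O2 1 atm, DMSO/chlorobenzene, 80 °C). The sequence is palladium enolate formation, β-hydride elimination and dienone–phenol tautomerisation, and it comes back to the route at 7.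

3. **Step 1.**
   - Risk: slow acylation because the C26 alcohol dissolves poorly, so that O-to-N acyl migration of the activated acid consumes it as an N-acylurea.
   - Fallback: the polarity of the ester bond formation is reversed. Setting out from 2, MsCl and Et3N in warm CH2Cl2/THF should give hexacosyl methanesulfonate F2. This alkylates the caesium carboxylate of 1 (Cs2CO3, DMF/THF, 60 °C) by SN2 displacement at the primary carbon and comes back to the route at 3.

**Further compounds**
F0 | step 2 | none | none
F1 | step 3 | hexacosyl 3-(4-oxocyclohex-1-en-1-yl)propanoate | CCCCCCCCCCCCCCCCCCCCCCCCCCOC(=O)CCC1=CCC(=O)CC1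
F2 | step 1 | hexacosyl methanesulfonate | CCCCCCCCCCCCCCCCCCCCCCCCCCOS(C)(=O)=O
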